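**Plan**
1. The retrosynthesis first cuts the ester bond at O10 to (9Z)-16-hydroxyhexadec-9-enoic acid, then the C2–C12 bond (the formyl carbon, put on through a C2 enol triflate) and the C10–O bond (allylic oxidation, then reduction, in ring B).
2. Ring C is then contracted by cutting C2–C3 and C3–C4. This is possible because C2, the ring C carbon next to quaternary C1, carries a one-carbon branch and can pass through the ketone level, while C3 and C4 are plain methylenes. Removing C3 leaves a cyclobutanone C1–C2(=O)–C4–C5 fused to ring A.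
3. The cyclobutanone is cut at C1–C5 and C2–C4 into a keteniminium ion (from a C1 carboxamide on cyclohexene ring B) and a vinyl group on a CMe2 tether at C7. The C7–C6 bond is cut by a Claisen rearrangement from an allylic C9–O bond, and C15 is cut at an alkenyl iodide.
4. Forward order: ring B (Birch reduction of 3-methoxybenzoic acid), then the C7 side chain, then ring A together with the four-membered ring in one [2+2] step, then ring C by one-carbon enlargement, then C10–O, C12 and the side-chain ester.
5. Stereochemistry: the C9 carbinol comes from a CBS reduction and is relayed to C7 by the suprafacial [3,3] shift. C7 alone then fixes C1 and C5 in the [2+2] step. C10 comes from a Luche reduction anti to the C1–C5 bond, C2 from equilibration of the aldehyde, and the Z alkene from a Lindlar reduction.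

Key step: step 10

Remark (labels): names and reasons use cedrane numbering. C1 is the quaternary carbon; C1–C2–C3–C4–C5 is ring C (C2 bears the formyl carbon C12); C1–C5–C6(CMe2)–C7–C11 is ring A; C1–C10(C–O)–C9=C8–C7–C11 is ring B (C8 bears the carboxyl carbon C15).
Remark (assumption): the amide-bearing ring carbon (the later C1) is racemic in 3–5 and is carried as both epimers in 6–11; it becomes sp2 in step 9, where the two epimers should converge.

Step 1
Reactants: 1 3-methoxybenzoic acid
Product: 3 5-oxocyclohex-3-ene-1-carboxylic acid (racemic), via 1,4-dihydro acid 2 (not isolated)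
Conditions: Li, NH3(l), THF, t-BuOH, −78 °C; NH4Cl; then 2 M HCl, THF, rt
Reagents that add atoms: water, O
Why: Birch reduction of a benzoic acid protonates C1 and C4 and leaves the methoxy-bearing carbon olefinic; aqueous acid then hydrolyses the enol ether and moves the other double bond into conjugation, so ring B should arrive as a 5-substituted cyclohex-2-enone.

Step 2
Reactants: 3 5-oxocyclohex-3-ene-1-carboxylic acid
Product: 4 5-(pyrrolidine-1-carbonyl)cyclohex-2-en-1-one (racemic)
Conditions: DCC, HOBt (cat.), pyrrolidine, CH2Cl2, 0 °C → rt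
Reagents that add atoms: pyrrolidine, C1CCNC1
Why: carbodiimide amide coupling; the tertiary amide is the helper group that later becomes the keteniminium ion, and acylation of the amine should outrun reversible aza-Michael addition to the enone.

Step 3
Reactants: 4 5-(pyrrolidine-1-carbonyl)cyclohex-2-en-1-one
Product: 5 2-iodo-5-(pyrrolidine-1-carbonyl)cyclohex-2-en-1-one (racemic)
Conditions: I2, pyridine, CH2Cl2, rt
Reagents that add atoms: iodine, II
Why: α-iodination of the enone by pyridine addition, iodination and elimination (Johnson iodination) puts the handle for C15 on C8 and makes the alkenyl arm the large group for the next step.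

Step 4
Reactants: 5 2-iodo-5-(pyrrolidine-1-carbonyl)cyclohex-2-en-1-one
Product: 6 [(5R)-5-hydroxy-4-iodocyclohex-3-en-1-yl](pyrrolidin-1-yl)methanone (both epimers at the amide-bearing carbon)
Conditions: (S)-2-methyl-CBS-oxazaborolidine (20 mol %), catecholborane, toluene, −78 °C
Reagents that add atoms: none
Why: Corey–Bakshi–Shibata reduction; the α-iodoalkenyl arm acts as the large group, so hydride should reach the same carbonyl face in both enantiomers of 5 (reagent control over the remote centre) and set the R carbinol at C9.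

Step 5
Reactants: 6 [(5R)-5-hydroxy-4-iodocyclohex-3-en-1-yl](pyrrolidin-1-yl)methanone
Product: 7 2-(trimethylsilyl)ethyl (6R)-6-hydroxy-4-(pyrrolidine-1-carbonyl)cyclohex-1-ene-1-carboxylate
Conditions: Pd(OAc)2 (5 mol %), PPh3, CO (1 atm), Et3N, Me3SiCH2CH2OH, DMF, 60 °C
Reagents that add atoms: carbon monoxide, [C-]#[O+]; 2-(trimethylsilyl)ethanol, C[Si](C)(C)CCO
Why: palladium-catalysed alkoxycarbonylation of the alkenyl iodide (oxidative addition, CO insertion, alcoholysis) installs C15 at the acid oxidation level as a fluoride-labile ester without touching the carbinol centre.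

Step 6
Reactants: 7 2-(trimethylsilyl)ethyl (6R)-6-hydroxy-4-(pyrrolidine-1-carbonyl)cyclohex-1-ene-1-carboxylate
Product: 8 2-(trimethylsilyl)ethyl (6R)-6-[(2-methylprop-2-en-1-yl)oxy]-4-(pyrrolidine-1-carbonyl)cyclohex-1-ene-1-carboxylate
Conditions: NaH, Bu4NI (cat.), 3-bromo-2-methylprop-1-ene, THF, 0 °C
Reagents that add atoms: 3-bromo-2-methylprop-1-ene, C=C(C)CBr
Why: Williamson etherification of the secondary allylic alkoxide with a reactive allylic bromide; the stereocentre is not involved.

Step 7
Reactants: 8 2-(trimethylsilyl)ethyl (6R)-6-[(2-methylprop-2-en-1-yl)oxy]-4-(pyrrolidine-1-carbonyl)cyclohex-1-ene-1-carboxylate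
Product: 10 2-(trimethylsilyl)ethyl (6R)-6-(2-methyl-1-oxopropan-2-yl)-4-(pyrrolidine-1-carbonyl)cyclohex-1-ene-1-carboxylate, via isobutenyl ether 9 (not isolated)
Conditions: [Ir(coe)2Cl]2 (1 mol %), PCy3, NaBPh4, CH2Cl2–acetone, rt; then PPh3, toluene, 100 °C
Reagents that add atoms: none
Why: iridium hydride isomerisation of the 2-methylallyl ether to the 2-methylprop-1-enyl ether, then thermal Claisen [3,3] rearrangement through a chair transition state; the shift is suprafacial, so the C7–C6 bond should form on the face that carried the C9–O bond (R at C9 gives R at C7), while the gem-dimethyl carbon C6 is made and the double bond lands at C8=C9.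

Step 8
Reactants: 10 2-(trimethylsilyl)ethyl (6R)-6-(2-methyl-1-oxopropan-2-yl)-4-(pyrrolidine-1-carbonyl)cyclohex-1-ene-1-carboxylate
Product: 11 2-(trimethylsilyl)ethyl (6R)-6-(2-methylbut-3-en-2-yl)-4-(pyrrolidine-1-carbonyl)cyclohex-1-ene-1-carboxylate
Conditions: Ph3PCH3Br, KOtBu, THF, 0 °C
Reagents that add atoms: methyltriphenylphosphonium bromide, C[P+](c1ccccc1)(c1ccccc1)c1ccccc1.[Br-]
Why: Wittig methylenation of a non-enolisable neopentyl aldehyde gives the vinyl group (C5=C4) that is the two-carbon partner of the cycloaddition.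

Step 9
Reactants: 11 2-(trimethylsilyl)ethyl (6R)-6-(2-methylbut-3-en-2-yl)-4-(pyrrolidine-1-carbonyl)cyclohex-1-ene-1-carboxylate
Product: 14 2-(trimethylsilyl)ethyl 2-oxo-3,12-dinorcedr-8-en-15-oate (cyclobutanone C1–C2(=O)–C4–C5 cis-fused to ring A), via keteniminium triflate 12 (not isolated), via cyclobutaniminium triflate 13 (not isolated)
Conditions: Tf2O, 2,4,6-collidine, ClCH2CH2Cl, 80 °C; then aq. NaHCO3
Reagents that add atoms: water, O
Why: intramolecular keteniminium–alkene [2+2] cycloaddition (Ghosez); O-triflation and loss of the C1 proton give the keteniminium ion, whose electrophilic central carbon C2 bonds to the terminal alkene carbon C4 while C1 bonds to C5, and because the three-atom tether from C7 reaches only one face of C1, only the cis-bridged, cis-fused adduct can form, so C7 alone should set C1 and C5 and both epimers of 11 converge.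

Step 10
Reactants: 14 2-(trimethylsilyl)ethyl 2-oxo-3,12-dinorcedr-8-en-15-oate
Product: 16 2-(trimethylsilyl)ethyl 2-oxo-12-norcedr-8-en-15-oate (cyclopentanone ring C), via β-keto silane 15 (not isolated)
Conditions: Me3SiCHN2, Sc(OTf)3 (10 mol %), toluene, −78 → 0 °C; then 1 M HCl, THF, rt
Reagents that add atoms: (trimethylsilyl)diazomethane, C[Si](C)(C)C=[N+]=[N-]
Why: Sc(OTf)3 activates the strained cyclobutanone carbonyl C2, the diazo carbon adds to it, and loss of N2 from the diazonium alkoxide triggers a 1,2-shift of the ring methylene C4 from C2 to the incoming carbon C3, which forms the C3–C4 bond and enlarges the four-membered ring to ring C; the β-keto silane is then protodesilylated. The closest known reaction type is the Lewis acid-catalysed homologation of 2-substituted cyclobutanones with trimethylsilyldiazomethane (Tiffeneau–Demjanov-type ring expansion). Ring C is closed by ring enlargement through a suprafacial 1,2-alkyl shift with retention at C4, not by an exo or endo cyclisation, and relief of cyclobutanone strain (about 26 kcal/mol) drives it. No lasting stereocentre is made: the silyl-bearing C3 becomes CH2, and C1 and C5 are untouched. The step needs regioselectivity (migration of C4, not of quaternary C1) and chemoselectivity (one insertion, no dipolar addition to the enoate). The first should be secured by the fully substituted C1 and the bulky silyl group, which place the leaving N2 anti to the C2–C4 bond; the second by the low temperature and the much higher reactivity of the strained ketone than of the cyclopentanone product or the trisubstituted enoate.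

Step 11
Reactants: 16 2-(trimethylsilyl)ethyl 2-oxo-12-norcedr-8-en-15-oate
Product: 17 2-(trimethylsilyl)ethyl 2,10-dioxo-12-norcedr-8-en-15-oate
Conditions: Rh2(caprolactamate)4 (1 mol %), t-BuOOH (aq.), K2CO3, CH2Cl2, rt
Reagents that add atoms: tert-butyl hydroperoxide, CC(C)(C)OO
Why: dirhodium-catalysed allylic oxidation with tert-butyl hydroperoxide (hydrogen abstraction by the tert-butylperoxyl radical) should attack the only usable allylic position, the ring B methylene C10, because C7 is a bridgehead whose radical cannot conjugate.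

Step 12
Reactants: 17 2-(trimethylsilyl)ethyl 2,10-dioxo-12-norcedr-8-en-15-oate
Product: 18 2-(trimethylsilyl)ethyl 10-oxo-2-(trifluoromethanesulfonyloxy)-12-norcedra-2,8-dien-15-oate
Conditions: KHMDS, PhNTf2, THF, −78 °C
Reagents that add atoms: N-phenylbis(trifluoromethanesulfonimide), O=S(=O)(N(c1ccccc1)S(=O)(=O)C(F)(F)F)C(F)(F)F
Why: kinetic enolisation and O-sulfonylation; the C2 ketone can enolise only towards C3 (C1 is quaternary) and the C10 ketone has no removable α- or γ-hydrogen, so one enol triflate should form, which masks C2 during the reduction and is the handle for C12.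

Step 13
Reactants: 18 2-(trimethylsilyl)ethyl 10-oxo-2-(trifluoromethanesulfonyloxy)-12-norcedra-2,8-dien-15-oate
Product: 19 2-(trimethylsilyl)ethyl 10-hydroxy-2-(trifluoromethanesulfonyloxy)-12-norcedra-2,8-dien-15-oate (C10–O on the side of the C5–C6 bridge)
Conditions: NaBH4, CeCl3·7H2O, MeOH, −78 °C
Reagents that add atoms: none
Why: Luche 1,2-reduction; the C1–C5 bond stands perpendicular to the C10 carbonyl plane, so hydride should add anti to it (Felkin–Anh-type approach from the face of the one-carbon bridge) and leave the C10–O bond on the side of the two-carbon bridge, as required.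

Step 14
Reactants: 20 6-bromohexan-1-ol
Product: 21 [(6-bromohexyl)oxy](tert-butyl)dimethylsilane
Conditions: t-BuMe2SiCl, imidazole, CH2Cl2, rt
Reagents that add atoms: tert-butyl(chloro)dimethylsilane, CC(C)(C)[Si](C)(C)Cl
Why: silylation of the primary alcohol protects the future C16 hydroxyl through the alkylation and the late steps.

Step 15
Reactants: 21 [(6-bromohexyl)oxy](tert-butyl)dimethylsilane; 22 dec-9-ynoic acid
Product: 23 16-[(tert-butyldimethylsilyl)oxy]hexadec-9-ynoic acid
Conditions: 22, n-BuLi (2.1 equiv), THF–HMPA, −78 → 0 °C; then 21, rt; aq. HCl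
Reagents that add atoms: none
Why: SN2 alkylation of the lithium acetylide of the carboxylate dianion by the primary bromide joins C1–C10 to C11–C16 of the side chain.

Step 16
Reactants: 23 16-[(tert-butyldimethylsilyl)oxy]hexadec-9-ynoic acid
Product: 24 (9Z)-16-[(tert-butyldimethylsilyl)oxy]hexadec-9-enoic acid
Conditions: H2 (1 atm), Pd/CaCO3 poisoned with Pb(OAc)2, quinoline, EtOAc, rt
Reagents that add atoms: none
Why: Lindlar semihydrogenation adds H2 syn on the poisoned palladium surface and should stop at the Z alkene.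

Step 17
Reactants: 19 2-(trimethylsilyl)ethyl 10-hydroxy-2-(trifluoromethanesulfonyloxy)-12-norcedra-2,8-dien-15-oate; 24 (9Z)-16-[(tert-butyldimethylsilyl)oxy]hexadec-9-enoic acid
Product: 25 the C10 ester of 19 with 24
Conditions: 24, 2,4,6-Cl3C6H2COCl, Et3N, THF, rt; then 19, DMAP, toluene, 60 °C
Reagents that add atoms: none
Why: Yamaguchi esterification (mixed anhydride, acyl transfer by DMAP) should acylate the hindered secondary allylic alcohol without change at C10.

Step 18
Reactants: 25 the C10 ester of 19 with 24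
Product: 26 the C2 carbaldehyde (2-formyl-2,8-diene, enal) corresponding to 25
Conditions: Pd(OAc)2 (5 mol %), dppp, CO (1 atm), Et3SiH, Et3N, DMF, 70 °C
Reagents that add atoms: carbon monoxide, [C-]#[O+]
Why: palladium-catalysed reductive carbonylation of the alkenyl triflate (oxidative addition, CO insertion, hydride transfer from the silane) installs the formyl carbon C12 on C2.

Step 19
Reactants: 26 the C2 carbaldehyde (enal)
Product: 28 2-(trimethylsilyl)ethyl 10-{[(9Z)-16-[(tert-butyldimethylsilyl)oxy]hexadec-9-enoyl]oxy}-12-oxocedr-8-en-15-oate (target configuration at C2), via C2-epimer mixture 27 (not isolated)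
Conditions: [(Ph3P)CuH]6, toluene, H2O, rt; then DBU (cat.), CH2Cl2, rt
Reagents that add atoms: none
Why: copper hydride conjugate reduction (Stryker) should prefer the enal over the hindered enoate and the isolated alkene, and the amidine base then equilibrates C2 through the enol to the epimer with the formyl group anti to the C10 acyloxy group (the other epimer has a 1,3-syn C12/O10 contact), which is the required configuration.

Step 20
Reactants: 28 2-(trimethylsilyl)ethyl 10-{[(9Z)-16-[(tert-butyldimethylsilyl)oxy]hexadec-9-enoyl]oxy}-12-oxocedr-8-en-15-oate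
Product: 29 CNP0214056.2, 10-{[(9Z)-16-hydroxyhexadec-9-enoyl]oxy}-12-oxocedr-8-en-15-oic acid
Conditions: Bu4NF, AcOH, THF, 0 °C → rt
Reagents that add atoms: none
Why: fluoride cleaves the silyl ether and, by β-elimination of the 2-(trimethylsilyl)ethyl group, frees the acid; the acetic acid buffer should keep the aldehyde, the allylic ester and the Z alkene intact.

**Compound list**
1 | 3-methoxybenzoic acid | COc1cccc(c1)C(=O)O | starting material
2 | 3-methoxycyclohexa-2,5-diene-1-carboxylic acid (1,4-dihydro acid) | COC1=CC(C(=O)O)C=CC1 | intermediate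
3 | 5-oxocyclohex-3-ene-1-carboxylic acid (racemic) | O=C1CC(C(=O)O)CC=C1 | intermediate
4 | 5-(pyrrolidine-1-carbonyl)cyclohex-2-en-1-one (racemic) | O=C1CC(C(=O)N2CCCC2)CC=C1 | intermediate
5 | 2-iodo-5-(pyrrolidine-1-carbonyl)cyclohex-2-en-1-one (racemic) | O=C1CC(C(=O)N2CCCC2)CC=C1I | intermediate
6 | [(5R)-5-hydroxy-4-iodocyclohex-3-en-1-yl](pyrrolidin-1-yl)methanone, both C1 epimers | O[C@@H]1CC(C(=O)N2CCCC2)CC=C1I | intermediate
7 | 2-(trimethylsilyl)ethyl (6R)-6-hydroxy-4-(pyrrolidine-1-carbonyl)cyclohex-1-ene-1-carboxylate, both C4 epimers | O[C@@H]1CC(C(=O)N2CCCC2)CC=C1C(=O)OCC[Si](C)(C)C | intermediate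
8 | 2-(trimethylsilyl)ethyl (6R)-6-[(2-methylprop-2-en-1-yl)oxy]-4-(pyrrolidine-1-carbonyl)cyclohex-1-ene-1-carboxylate | C=C(C)CO[C@@H]1CC(C(=O)N2CCCC2)CC=C1C(=O)OCC[Si](C)(C)C | intermediate
9 | 2-(trimethylsilyl)ethyl (6R)-6-[(2-methylprop-1-en-1-yl)oxy]-4-(pyrrolidine-1-carbonyl)cyclohex-1-ene-1-carboxylate (isobutenyl ether) | CC(C)=CO[C@@H]1CC(C(=O)N2CCCC2)CC=C1C(=O)OCC[Si](C)(C)C | intermediate
10 | 2-(trimethylsilyl)ethyl (6R)-6-(2-methyl-1-oxopropan-2-yl)-4-(pyrrolidine-1-carbonyl)cyclohex-1-ene-1-carboxylate | O=CC(C)(C)[C@H]1CC(C(=O)N2CCCC2)CC=C1C(=O)OCC[Si](C)(C)C | intermediate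
11 | 2-(trimethylsilyl)ethyl (6R)-6-(2-methylbut-3-en-2-yl)-4-(pyrrolidine-1-carbonyl)cyclohex-1-ene-1-carboxylate | C=CC(C)(C)[C@H]1CC(C(=O)N2CCCC2)CC=C1C(=O)OCC[Si](C)(C)C | intermediate
12 | keteniminium triflate from 11 (ring carbon C1 doubly bonded to C2=N+) | C=CC(C)(C)[C@H]1CC(=C=[N+]2CCCC2)CC=C1C(=O)OCC[Si](C)(C)C.[O-]S(=O)(=O)C(F)(F)F | intermediate
13 | cyclobutaniminium triflate (pyrrolidinium ylidene at C2 of the four-membered ring) | CC1(C)[C@H]2C[C@@]3(CC=C2C(=O)OCC[Si](C)(C)C)C(=[N+]4CCCC4)C[C@@H]13.[O-]S(=O)(=O)C(F)(F)F | intermediate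
14 | 2-(trimethylsilyl)ethyl 2-oxo-3,12-dinorcedr-8-en-15-oate (cyclobutanone C1–C2(=O)–C4–C5 cis-fused to ring A; C1, C5, C7 as in the target) | CC1(C)[C@H]2C[C@@]3(CC=C2C(=O)OCC[Si](C)(C)C)C(=O)C[C@@H]13 | intermediate
15 | 2-(trimethylsilyl)ethyl 2-oxo-3-(trimethylsilyl)-12-norcedr-8-en-15-oate (β-keto silane, C3 configuration open) | CC1(C)[C@H]2C[C@@]3(CC=C2C(=O)OCC[Si](C)(C)C)C(=O)C([Si](C)(C)C)C[C@@H]13 | intermediate
16 | 2-(trimethylsilyl)ethyl 2-oxo-12-norcedr-8-en-15-oate | CC1(C)[C@H]2C[C@@]3(CC=C2C(=O)OCC[Si](C)(C)C)C(=O)CC[C@@H]13 | intermediate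
17 | 2-(trimethylsilyl)ethyl 2,10-dioxo-12-norcedr-8-en-15-oate | CC1(C)[C@H]2C[C@@]3(C(=O)C=C2C(=O)OCC[Si](C)(C)C)C(=O)CC[C@@H]13 | intermediate
18 | 2-(trimethylsilyl)ethyl 10-oxo-2-(trifluoromethanesulfonyloxy)-12-norcedra-2,8-dien-15-oate | CC1(C)[C@H]2C[C@@]3(C(=O)C=C2C(=O)OCC[Si](C)(C)C)C(OS(=O)(=O)C(F)(F)F)=CC[C@@H]13 | intermediate
19 | 2-(trimethylsilyl)ethyl 10-hydroxy-2-(trifluoromethanesulfonyloxy)-12-norcedra-2,8-dien-15-oate (C10 as in the target) | CC1(C)[C@H]2C[C@@]3([C@@H](O)C=C2C(=O)OCC[Si](C)(C)C)C(OS(=O)(=O)C(F)(F)F)=CC[C@@H]13 | intermediate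
20 | 6-bromohexan-1-ol | OCCCCCCBr | starting material
21 | [(6-bromohexyl)oxy](tert-butyl)dimethylsilane | CC(C)(C)[Si](C)(C)OCCCCCCBr | intermediate
22 | dec-9-ynoic acid | C#CCCCCCCCC(=O)O | starting material
23 | 16-[(tert-butyldimethylsilyl)oxy]hexadec-9-ynoic acid | CC(C)(C)[Si](C)(C)OCCCCCCC#CCCCCCCCC(=O)O | intermediate
24 | (9Z)-16-[(tert-butyldimethylsilyl)oxy]hexadec-9-enoic acid | CC(C)(C)[Si](C)(C)OCCCCCC/C=C\CCCCCCCC(=O)O | intermediate
25 | 2-(trimethylsilyl)ethyl 10-{[(9Z)-16-[(tert-butyldimethylsilyl)oxy]hexadec-9-enoyl]oxy}-2-(trifluoromethanesulfonyloxy)-12-norcedra-2,8-dien-15-oate | CC1(C)[C@H]2C[C@@]3([C@@H](OC(=O)CCCCCCC/C=C\CCCCCCO[Si](C)(C)C(C)(C)C)C=C2C(=O)OCC[Si](C)(C)C)C(OS(=O)(=O)C(F)(F)F)=CC[C@@H]13 | intermediate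
26 | 2-(trimethylsilyl)ethyl 10-{[(9Z)-16-[(tert-butyldimethylsilyl)oxy]hexadec-9-enoyl]oxy}-12-oxocedra-2,8-dien-15-oate (enal) | CC1(C)[C@H]2C[C@@]3([C@@H](OC(=O)CCCCCCC/C=C\CCCCCCO[Si](C)(C)C(C)(C)C)C=C2C(=O)OCC[Si](C)(C)C)C(C=O)=CC[C@@H]13 | intermediate
27 | the saturated aldehyde 28 as a mixture of both C2 epimers | CC1(C)[C@H]2C[C@@]3([C@@H](OC(=O)CCCCCCC/C=C\CCCCCCO[Si](C)(C)C(C)(C)C)C=C2C(=O)OCC[Si](C)(C)C)C(C=O)CC[C@@H]13 | intermediate
28 | 2-(trimethylsilyl)ethyl 10-{[(9Z)-16-[(tert-butyldimethylsilyl)oxy]hexadec-9-enoyl]oxy}-12-oxocedr-8-en-15-oate (all centres as in the target) | CC1(C)[C@H]2C[C@@]3([C@@H](OC(=O)CCCCCCC/C=C\CCCCCCO[Si](C)(C)C(C)(C)C)C=C2C(=O)OCC[Si](C)(C)C)[C@@H](C=O)CC[C@@H]13 | intermediate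
29 | CNP0214056.2, 10-{[(9Z)-16-hydroxyhexadec-9-enoyl]oxy}-12-oxocedr-8-en-15-oic acid | CC1(C)[C@H]2C[C@@]3([C@@H](OC(=O)CCCCCCC/C=C\CCCCCCO)C=C2C(=O)O)[C@@H](C=O)CC[C@@H]13 | target

Total step count: 20. Longest linear sequence: 17 steps (steps 1–13 and 17–20).

**Steps most likely to fail**

Step 9 is the riskiest. The cationic cyclisation has to join the quaternary C1 to a carbon next to the quaternary C6. It may stall, lose a proton to an unsaturated amide, or divert through cation rearrangement next to C6. The fallback replaces the keteniminium ion by a neutral ketene, which adds to the alkene in a concerted way without a free cation. It sets out from 11. Activation of the amide and silane reduction (Tf2O, 2-fluoropyridine, Et3SiH, −78 → 0 °C, then aqueous citric acid) should give 2-(trimethylsilyl)ethyl (6R)-4-formyl-6-(2-methylbut-3-en-2-yl)cyclohex-1-ene-1-carboxylate F1. Pinnick oxidation (NaClO2, NaH2PO4, 2-methylbut-2-ene) should give (5R)-5-(2-methylbut-3-en-2-yl)-4-{[2-(trimethylsilyl)ethoxy]carbonyl}cyclohex-3-ene-1-carboxylic acid F2. Oxalyl chloride with catalytic DMF should give the acid chloride F3. Dehydrochlorination (Et3N, toluene, reflux) should give the ketene F4, whose intramolecular [2+2] cycloaddition comes back to the route at 14.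

Step 10 may give the wrong regiochemistry (migration of the quaternary C1 instead of C4) or a second insertion. The fallback builds C3 onto both C2 and C4 before any bond is broken, so the regiochemistry is fixed by construction (Ito–Saegusa ring enlargement). It sets out from 14. Kinetic enolisation and silylation (LDA, Me3SiCl, THF, −78 °C), possible only towards C4, should give the cyclobutenyl silyl ether F5. Simmons–Smith cyclopropanation (Et2Zn, CH2I2, CH2Cl2) should give the siloxycyclopropane F6. FeCl3 in DMF should cleave the internal C2–C4 bond to the β-chloro ketone F7. NaOAc in MeOH should eliminate HCl to the cyclopentenone F8. Conjugate reduction ([(Ph3P)CuH]6, toluene, H2O) comes back to the route at 16.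

Step 19 may fail through loss of chemoselectivity: copper hydride may also reduce the ring B enoate or attack the allylic ester. The fallback replaces the hydride conjugate reduction by a redox isomerisation and sets out from 26. Luche reduction (NaBH4, CeCl3·7H2O, MeOH, −78 °C) should give the allylic alcohol F9. Isomerisation of the primary allylic alcohol to the saturated aldehyde ([Ir(cod)(PCy3)(py)]PF6 activated with H2, THF, rt) should give 27, and the same DBU equilibration comes back to the route at 28. The bias at C2 rests on the 1,3-syn C12/O10 contact in the unwanted epimer and is a prediction, not a result.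

Further compounds
F1 | step 9 | 2-(trimethylsilyl)ethyl (6R)-4-formyl-6-(2-methylbut-3-en-2-yl)cyclohex-1-ene-1-carboxylate | C=CC(C)(C)[C@H]1CC(C=O)CC=C1C(=O)OCC[Si](C)(C)C
F2 | step 9 | (5R)-5-(2-methylbut-3-en-2-yl)-4-{[2-(trimethylsilyl)ethoxy]carbonyl}cyclohex-3-ene-1-carboxylic acid | C=CC(C)(C)[C@H]1CC(C(=O)O)CC=C1C(=O)OCC[Si](C)(C)C
F3 | step 9 | acid chloride of F2 | C=CC(C)(C)[C@H]1CC(C(=O)Cl)CC=C1C(=O)OCC[Si](C)(C)C
F4 | step 9 | ketene from F3 (ring carbon C1 doubly bonded to C2=O) | C=CC(C)(C)[C@H]1CC(=C=O)CC=C1C(=O)OCC[Si](C)(C)C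
F5 | step 10 | cyclobutenyl trimethylsilyl ether of 14 (C2(OSiMe3)=C4) | CC1(C)[C@H]2C[C@@]3(CC=C2C(=O)OCC[Si](C)(C)C)C(O[Si](C)(C)C)=C[C@@H]13
F6 | step 10 | siloxycyclopropane (C3 bridging C2 and C4; configuration at C2 and C4 open, lost on cleavage) | CC1(C)[C@H]2C[C@@]3(CC=C2C(=O)OCC[Si](C)(C)C)C4(O[Si](C)(C)C)CC4[C@@H]13
F7 | step 10 | 2-(trimethylsilyl)ethyl 4-chloro-2-oxo-12-norcedr-8-en-15-oate (C4 configuration open) | CC1(C)[C@H]2C[C@@]3(CC=C2C(=O)OCC[Si](C)(C)C)C(=O)CC(Cl)[C@@H]13
F8 | step 10 | 2-(trimethylsilyl)ethyl 2-oxo-12-norcedra-3,8-dien-15-oate (cyclopentenone) | CC1(C)[C@H]2C[C@@]3(CC=C2C(=O)OCC[Si](C)(C)C)C(=O)C=C[C@@H]13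
F9 | step 19 | 2-(trimethylsilyl)ethyl 10-{[(9Z)-16-[(tert-butyldimethylsilyl)oxy]hexadec-9-enoyl]oxy}-12-hydroxycedra-2,8-dien-15-oate (allylic alcohol) | CC1(C)[C@H]2C[C@@]3([C@@H](OC(=O)CCCCCCC/C=C\CCCCCCO[Si](C)(C)C(C)(C)C)C=C2C(=O)OCC[Si](C)(C)C)C(CO)=CC[C@@H]13
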